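## Analysis of the target

The target is a 2,3-dihydro-1,4-benzodioxine (O1, C2, C3, O4, C4a, C5–C8, C8a) of the neolignan type. C2 carries a 3,4,5-trimethoxyphenyl group, C3 a methyl group, C5 a methoxy group and C7 an (E)-3-oxoprop-1-enyl chain. The only stereocentres are the neighbouring C2 and C3, both R, so the aryl and methyl groups are trans on the dioxane half-chair. The sensitive groups are the enal, which is a Michael acceptor and does not tolerate strong base or nucleophiles, and the C2–O1 bond, a benzylic aryl ether next to an electron-rich arene that can ionise in strong acid. The difficulty is regiochemical as much as stereochemical. The two ring oxygens are not equivalent: O4 lies next to the C5 methoxy group and is bound to the methyl-bearing C3, whereas O1 is bound to the benzylic C2. A route that starts from a catechol has to tell them apart. The strategy rests on ring A: C8a and C7 are ortho and para to C4a, the carbon that bears O4, and the other ortho position (C5) holds the methoxy group. A 2,4-dibromo-6-methoxyphenyl ether therefore carries its two C–Br bonds on exactly the carbons where O1 and the propenal chain must be attached.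

## Retrosynthetic reasoning

**12 to 8 and 9.** The first cut removes two ring A bonds together: O1–C8a and the bond from C7 to the first alkene carbon. Both end on the carbons ortho and para to C4a, so the precursor is the dibromoaryl ether 8, whose halogen pattern is that of phenol 1. Neither bond touches C2 or C3. Cutting O1–C2 or O4–C3 instead would place a substitution at a stereocentre, for C2 an easily ionised benzylic one, at the end of the route. The gain is threefold: both stereocentres sit in an open chain, O4 is already tied to C3 so the ring oxygens cannot be confused, and the enal appears only in the last work-up. In the forward direction copper must join the C1 alkoxide of 8 to the ortho bromide to give 10. Palladium must then couple the para bromide of 10 with acetal 9 to give 11, and acid must unmask 12.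

**8 to 7.** The carbinol C–H bond at C1 of 8 (the later C2) is traced back to ketone 7. The neighbouring C2 centre is then used to control the new one, and the aryl group can be brought in as a carbon nucleophile. The forward reduction must deliver hydride to the face that gives the threo (1R,2R) alcohol, the non-chelation outcome.

**7 to 4 and 5.** The carbonyl–aryl bond is cut. Bromide 5 is symmetrical, so its Grignard reagent 6 is formed without a regiochemical question. Amide 4 accepts one equivalent of 6 and stops at the ketone. The forward step must leave the two C–Br bonds of 4 and the α-stereocentre untouched.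

**4 to 3.** The amide is derived from ester 3 by exchange at the acyl carbon. No skeletal bond changes; the step only prepares the carbonyl group for single addition.

**3 to 1 and 2.** The aryl ether bond (O4–C3 of the target) is cut at the stereocentre and formed by Mitsunobu substitution. Phenol 1 is acidic and 2 has one hydroxyl group, so the coupling is unambiguous. Inversion turns the S centre of 2 into the R centre required at C3.

## Alternatives that were turned down

**Alternative 1:** This plan cuts C2–C3 and C2–aryl by a double boronate homologation. LiCHCl2 adds to the boron of the α-aryloxyethyl boronate A1 and a 1,2-shift with loss of chloride forms C2–C3. Grignard reagent 6 then forms a second borate, and aryl migration displaces the remaining chloride to give A2. No ring closes.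
- For it: the C2-symmetric diol on boron controls the new benzylic centre by reagent control. This is stronger than the substrate-controlled reduction used here for C2, and the assembly is convergent.
- Against it: in A2 and its α-chloro precursor boron sits β to an aryloxy leaving group. Each borate formed can lose aryloxide by β-elimination instead of undergoing the 1,2-shift.
- Against it: A1 has only one bromide, so the chain must be built afterwards from a masked formyl group. After A2 the route still needs C–B oxidation, copper ring closure, acetal removal and olefination, and A1 itself needs a homologation and a phenoxide displacement.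
- Comparison: the chosen route is about half as long and takes C3 from the chiral pool. It accepts weaker control at C2 in exchange for forming ring and chain in one operation.

**Alternative 2:** This plan cuts O4–C3 in the ring-closing step. The branched allylic aryl ether A3 would come from enantioselective allylic etherification with [Ir(cod)Cl]2 and a chiral phosphoramidite, which forms O1–C2. Iodine then activates the vinyl group and the free C4a phenol attacks the internal carbon in a 6-exo closure, giving A4 with an iodomethyl group on C3.
- For it: C2 is set by catalysis and not from a chiral-pool reagent, and no enolisable α-aryloxy ketone appears. On these two points it is the better plan.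
- Against it: C3 is created in the cyclisation by 1,2-induction from C2 alone. A trans preference is plausible but not secured, and the electron-rich trimethoxyphenyl ring can be iodinated in competition.
- Against it: the phenol partner is a catechol whose two hydroxyl groups must be differentiated, so the regiochemical problem returns. After A4 the iodide must be reduced to methyl and the ester taken to the enal in three further steps.
- Comparison: the chosen route brings the methyl group in with 2 and the chain by direct coupling, so neither correction is needed.

**Alternative 3:** This plan cuts O1–C2 and O4–C4a. The phenoxide of A5 opens the cis-epoxide A6 at the benzylic carbon with inversion, and the C3 alkoxide set free closes onto the C4a bromide under CuI catalysis to give A7.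
- For it: it is the most convergent plan. The trans relation follows stereospecifically from the epoxide geometry, so no diastereoselection is needed, which is better than the reduction step of the chosen route.
- Against it: attack at the other epoxide carbon would, after closure, give the regioisomeric dioxane with aryl and methyl exchanged. Any ionisation at the electron-rich benzylic carbon erodes the inversion.
- Against it: the bromine of A5 lies between hydroxyl and methoxy, a position that direct bromination does not favour. The copper closure at this doubly ortho-substituted carbon is more hindered than closure at C8a, and the ester of A7 needs three steps to become the enal.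
- Comparison: the chosen route fixes O4–C3 first by an unambiguous substitution and closes at a carbon with one ortho substituent.

Key step: step 5

Assumption: phenol 1 is taken as a purchasable compound. Ring locants are those of 2,3-dihydro-1,4-benzodioxine, and C1/C2 are those of the propane chain in the open-chain compounds.

## Route

Step 1
Reactants: 1 2,4-dibromo-6-methoxyphenol; 2 ethyl (S)-lactate
Product: 3 ethyl (2R)-2-(2,4-dibromo-6-methoxyphenoxy)propanoate
Conditions: PPh3, DIAD, THF, 0 °C to rt
Reagents that add atoms: none
Why: Mitsunobu etherification: the acidic phenol 1 protonates the PPh3–DIAD betaine and its phenoxide displaces the oxyphosphonium group at the secondary carbon of 2 by SN2 with inversion, so the S centre of the lactate becomes the R centre that ends as C3. The step fixes the O4–C3 bond, and with it the regiochemistry of the dioxane, before any ring exists.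

Step 2
Reactants: 3 ethyl (2R)-2-(2,4-dibromo-6-methoxyphenoxy)propanoate
Product: 4 (2R)-2-(2,4-dibromo-6-methoxyphenoxy)-N-methoxy-N-methylpropanamide
Conditions: MeNH(OMe)·HCl, iPrMgCl, THF, −20 to 0 °C; aq. NH4Cl
Reagents that add atoms: N,O-dimethylhydroxylamine hydrochloride, CNOC.Cl
Why: Ester aminolysis to the Weinreb amide by the chloromagnesium amide formed in the flask; at −20 °C this is an acyl substitution that leaves the α-C–H bond alone, so the R centre should be kept. iPrMgCl is consumed at once by the N–H protons, so free alkyl Grignard reagent is not available for bromine–magnesium exchange on the arene.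

Step 3
Reactants: 4 (2R)-2-(2,4-dibromo-6-methoxyphenoxy)-N-methoxy-N-methylpropanamide; 5 5-bromo-1,2,3-trimethoxybenzene
Product: 7 (2R)-2-(2,4-dibromo-6-methoxyphenoxy)-1-(3,4,5-trimethoxyphenyl)propan-1-one, via 3,4,5-trimethoxyphenylmagnesium bromide 6 (not isolated)
Conditions: 5, Mg, THF, 40 °C; then added to 4, THF, −20 to 0 °C; cold 1 M HCl
Reagents that add atoms: none
Why: Weinreb ketone synthesis: magnesium inserts into the single C–Br bond of symmetrical 5 to give 6, which adds once to 4 because the magnesium-chelated tetrahedral adduct holds until the acidic quench; over-addition and base-mediated epimerisation of the α-aryloxy ketone are thereby avoided. Aryl Grignard reagents exchange with aryl bromides only slowly below 0 °C without LiCl, so the two bromides of 4 should survive.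

Step 4
Reactants: 7 (2R)-2-(2,4-dibromo-6-methoxyphenoxy)-1-(3,4,5-trimethoxyphenyl)propan-1-one
Product: 8 (1R,2R)-2-(2,4-dibromo-6-methoxyphenoxy)-1-(3,4,5-trimethoxyphenyl)propan-1-ol
Conditions: KBH(s-Bu)3, THF, −78 °C; then H2O at −78 °C
Reagents that add atoms: none
Why: Diastereoselective ketone reduction under polar Felkin–Anh control: with the non-chelating potassium counter-ion the C–OAr bond stands perpendicular to the carbonyl plane and anti to the incoming bulky hydride, which passes the C2 hydrogen and not the methyl group; for the 2R ketone this sets C1 as R, the threo alcohol that becomes the trans ring. The dipole-minimised arrangement of C=O and C–OAr predicts the same face, and the aryl bromides are inert to the borohydride at −78 °C.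

Step 5
Reactants: 8 (1R,2R)-2-(2,4-dibromo-6-methoxyphenoxy)-1-(3,4,5-trimethoxyphenyl)propan-1-ol; 9 acrolein diethyl acetal
Product: 12 (2R,3R)-5-methoxy-3-methyl-7-[(E)-3-oxoprop-1-enyl]-2-(3,4,5-trimethoxyphenyl)-2,3-dihydro-1,4-benzodioxine, via 7-bromobenzodioxine 10 (not isolated), via enal diethyl acetal 11 (not isolated)
Conditions: CuI (10 mol%), 1,10-phenanthroline (10 mol%), Cs2CO3 (3 equiv), toluene, 110 °C; then 9 (3 equiv), Pd(OAc)2 (5 mol%), n-Bu4NOAc, KCl, DMF, 90 °C; then 2 M aq. HCl, rt
Reagents that add atoms: water, O
Why: Cs2CO3 deprotonates the C1 hydroxyl of 8, and the copper alkoxide of the CuI–phenanthroline complex inserts into the only C–Br bond within reach, the one ortho to the ether oxygen, to give a seven-membered cupracycle of trivalent copper; C–O reductive elimination then closes the six-membered dioxane ring of 10 (bond O1–C8a, formally a 6-exo attack of the alkoxide on the aryl carbon), the closest known reaction type being the copper-catalysed intramolecular Ullmann O-arylation of secondary alcohols with aryl bromides. No bond at a stereocentre is broken, so the (1R,2R) centres of 8 become (2R,3R) unchanged and no new stereocentre arises. Pd(OAc)2 is then reduced in the flask to zerovalent palladium, which adds to the remaining C7–Br bond of 10; syn insertion of the alkene of 9 puts the aryl group on the terminal carbon and syn β-hydride elimination of a benzylic hydrogen gives the E acetal 11, the known Heck route from aryl bromides and acrolein acetals to cinnamaldehydes. The acetate and chloride additives steer the elimination away from the acetal C–H bond, and the E geometry follows from the anti placement of aryl and acetal groups in the eliminating conformer. Aqueous HCl at room temperature hydrolyses the allylic acetal to enal 12, so the base-sensitive aldehyde never meets the carbonate. The selectivity needed is the assignment of each bromide to its own reaction: the tether makes closure at the ortho bromide intramolecular and much faster than any intermolecular etherification at the para bromide, CuI does not promote Heck coupling, and only one bromide is left when palladium enters. Both halves are established reaction types, and only their combination in one flask is untried.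

## Compound list

1 | 2,4-dibromo-6-methoxyphenol | COc1cc(Br)cc(Br)c1O | starting material
2 | ethyl (S)-lactate | CCOC(=O)[C@H](C)O | starting material
3 | ethyl (2R)-2-(2,4-dibromo-6-methoxyphenoxy)propanoate | CCOC(=O)[C@@H](C)Oc1c(Br)cc(Br)cc1OC | intermediate
4 | (2R)-2-(2,4-dibromo-6-methoxyphenoxy)-N-methoxy-N-methylpropanamide | CON(C)C(=O)[C@@H](C)Oc1c(Br)cc(Br)cc1OC | intermediate
5 | 5-bromo-1,2,3-trimethoxybenzene | COc1cc(Br)cc(OC)c1OC | starting material
6 | 3,4,5-trimethoxyphenylmagnesium bromide | COc1cc([Mg]Br)cc(OC)c1OC | intermediate (not isolated)
7 | (2R)-2-(2,4-dibromo-6-methoxyphenoxy)-1-(3,4,5-trimethoxyphenyl)propan-1-one | COc1cc(C(=O)[C@@H](C)Oc2c(Br)cc(Br)cc2OC)cc(OC)c1OC | intermediate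
8 | (1R,2R)-2-(2,4-dibromo-6-methoxyphenoxy)-1-(3,4,5-trimethoxyphenyl)propan-1-ol | COc1cc(Br)cc(Br)c1O[C@H](C)[C@H](O)c1cc(OC)c(OC)c(OC)c1 | intermediate
9 | acrolein diethyl acetal (3,3-diethoxyprop-1-ene) | C=CC(OCC)OCC | starting material
10 | (2R,3R)-7-bromo-5-methoxy-3-methyl-2-(3,4,5-trimethoxyphenyl)-2,3-dihydro-1,4-benzodioxine | COc1cc([C@H]2Oc3cc(Br)cc(OC)c3O[C@@H]2C)cc(OC)c1OC | intermediate (not isolated)
11 | (2R,3R)-7-[(E)-3,3-diethoxyprop-1-enyl]-5-methoxy-3-methyl-2-(3,4,5-trimethoxyphenyl)-2,3-dihydro-1,4-benzodioxine | COc1cc([C@H]2Oc3cc(/C=C/C(OCC)OCC)cc(OC)c3O[C@@H]2C)cc(OC)c1OC | intermediate (not isolated)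
12 | (2R,3R)-5-methoxy-3-methyl-7-[(E)-3-oxoprop-1-enyl]-2-(3,4,5-trimethoxyphenyl)-2,3-dihydro-1,4-benzodioxine | COc1cc([C@H]2Oc3cc(/C=C/C=O)cc(OC)c3O[C@@H]2C)cc(OC)c1OC | target

## Step count and weak points

Total: 5 steps. Longest linear sequence: 5 steps (from 1 and 2; 5 enters at step 3 and 9 at step 5).

**Step 5 (key step).**
- What may go wrong: the two catalyst systems may interfere. Phenanthroline, iodide and copper salts left from the first stage can occupy palladium and slow oxidative addition into the electron-rich C7–Br bond.
- What may go wrong: before that, the alkoxide may fragment by intramolecular displacement of the dibromophenoxide, which is a good leaving group.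
- What may go wrong: in the Heck stage, β-hydride elimination toward the acetal carbon would lead to the ester oxidation level.
- Fallback: the fallback sets out from 8 and separates the two bond formations. The CuI closure is run alone and 10 is isolated. Bromine–lithium exchange (n-BuLi, THF, −78 °C) and quench with DMF give (2R,3R)-5-methoxy-3-methyl-2-(3,4,5-trimethoxyphenyl)-2,3-dihydro-1,4-benzodioxine-7-carbaldehyde F1. Wittig olefination of F1 with (triphenylphosphoranylidene)acetaldehyde in toluene at 80 °C returns to the route at 12.

**Step 4.**
- What may go wrong: facial selectivity may be poor if the ketone oxygen, the ether oxygen and the ortho methoxy group still chelate the counter-ion and favour the opposite face. Enolisation before reduction would also erode C2.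
- Fallback: the fallback sets out from 7 and uses the chelate mode on purpose. Zn(BH4)2 in Et2O should give (1S,2R)-2-(2,4-dibromo-6-methoxyphenoxy)-1-(3,4,5-trimethoxyphenyl)propan-1-ol F2. Mitsunobu inversion of F2 with 4-nitrobenzoic acid, PPh3 and DIAD gives (1R,2R)-2-(2,4-dibromo-6-methoxyphenoxy)-1-(3,4,5-trimethoxyphenyl)propyl 4-nitrobenzoate F3. Methanolysis of F3 (K2CO3, MeOH) returns to the route at 8.

**Step 3.**
- What may go wrong: aryl groups may scramble by bromine–magnesium exchange between 6 and the dibromoarene, and C2 may lose configurational purity by enolisation of 4 or of the ketone during work-up.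
- Fallback: the fallback sets out from 2 and attaches the dibromoarene only after the ketone exists.
  - Silylation of 2 (TBSCl, imidazole) gives ethyl (2S)-2-[(tert-butyldimethylsilyl)oxy]propanoate F4.
  - Aminolysis of F4 as in step 2 gives (2S)-2-[(tert-butyldimethylsilyl)oxy]-N-methoxy-N-methylpropanamide F5.
  - Addition of 6 to F5 gives (2S)-2-[(tert-butyldimethylsilyl)oxy]-1-(3,4,5-trimethoxyphenyl)propan-1-one F6.
  - Buffered desilylation of F6 (TBAF, AcOH) gives (2S)-2-hydroxy-1-(3,4,5-trimethoxyphenyl)propan-1-one F7.
  - Mitsunobu coupling of F7 with 1 (inversion) returns to the route at 7.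

**Step 1.**
- What may go wrong: coupling may be incomplete because the phenol oxygen is flanked by bromine and methoxy. Elimination of the activated lactate and alkylation of the hydrazide are the competing processes.
- Fallback: the fallback sets out from 2. Triflation (Tf2O, 2,6-lutidine, CH2Cl2, −78 °C) gives ethyl (2S)-2-{[(trifluoromethyl)sulfonyl]oxy}propanoate F8. SN2 displacement of F8 by the potassium phenoxide of 1 (K2CO3, MeCN, 0 °C) proceeds with inversion and returns to the route at 3.

## Further compounds

F1 | step 5 | (2R,3R)-5-methoxy-3-methyl-2-(3,4,5-trimethoxyphenyl)-2,3-dihydro-1,4-benzodioxine-7-carbaldehyde | COc1cc([C@H]2Oc3cc(C=O)cc(OC)c3O[C@@H]2C)cc(OC)c1OC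
F2 | step 4 | (1S,2R)-2-(2,4-dibromo-6-methoxyphenoxy)-1-(3,4,5-trimethoxyphenyl)propan-1-ol | COc1cc(Br)cc(Br)c1O[C@H](C)[C@@H](O)c1cc(OC)c(OC)c(OC)c1
F3 | step 4 | (1R,2R)-2-(2,4-dibromo-6-methoxyphenoxy)-1-(3,4,5-trimethoxyphenyl)propyl 4-nitrobenzoate | COc1cc(Br)cc(Br)c1O[C@H](C)[C@H](OC(=O)c1ccc(cc1)[N+](=O)[O-])c1cc(OC)c(OC)c(OC)c1
F4 | step 3 | ethyl (2S)-2-[(tert-butyldimethylsilyl)oxy]propanoate | CCOC(=O)[C@H](C)O[Si](C)(C)C(C)(C)C
F5 | step 3 | (2S)-2-[(tert-butyldimethylsilyl)oxy]-N-methoxy-N-methylpropanamide | CON(C)C(=O)[C@H](C)O[Si](C)(C)C(C)(C)C
F6 | step 3 | (2S)-2-[(tert-butyldimethylsilyl)oxy]-1-(3,4,5-trimethoxyphenyl)propan-1-one | COc1cc(C(=O)[C@H](C)O[Si](C)(C)C(C)(C)C)cc(OC)c1OC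
F7 | step 3 | (2S)-2-hydroxy-1-(3,4,5-trimethoxyphenyl)propan-1-one | COc1cc(C(=O)[C@H](C)O)cc(OC)c1OC
F8 | step 1 | ethyl (2S)-2-{[(trifluoromethyl)sulfonyl]oxy}propanoate | CCOC(=O)[C@H](C)OS(=O)(=O)C(F)(F)F
A1 | alternative 1 | (4S,5S)-2-{(1S)-1-[2-bromo-4-(1,3-dioxolan-2-yl)-6-methoxyphenoxy]ethyl}-4,5-dicyclohexyl-1,3,2-dioxaborolane | C[C@@H](Oc1c(Br)cc(C2OCCO2)cc1OC)B1O[C@@H](C2CCCCC2)[C@H](C2CCCCC2)O1
A2 | alternative 1 | (4S,5S)-2-{(1R,2R)-2-[2-bromo-4-(1,3-dioxolan-2-yl)-6-methoxyphenoxy]-1-(3,4,5-trimethoxyphenyl)propyl}-4,5-dicyclohexyl-1,3,2-dioxaborolane | C[C@@H](Oc1c(Br)cc(C2OCCO2)cc1OC)[C@@H](c1cc(OC)c(OC)c(OC)c1)B1O[C@@H](C2CCCCC2)[C@H](C2CCCCC2)O1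
A3 | alternative 2 | methyl 4-hydroxy-3-methoxy-5-{[(1S)-1-(3,4,5-trimethoxyphenyl)prop-2-en-1-yl]oxy}benzoate | C=C[C@H](Oc1cc(C(=O)OC)cc(OC)c1O)c1cc(OC)c(OC)c(OC)c1
A4 | alternative 2 | methyl (2R,3S)-3-(iodomethyl)-5-methoxy-2-(3,4,5-trimethoxyphenyl)-2,3-dihydro-1,4-benzodioxine-7-carboxylate (2,3-trans) | COc1cc([C@H]2Oc3cc(C(=O)OC)cc(OC)c3O[C@@H]2CI)cc(OC)c1OC
A5 | alternative 3 | methyl 4-bromo-3-hydroxy-5-methoxybenzoate | COC(=O)c1cc(O)c(Br)c(OC)c1
A6 | alternative 3 | (2R,3S)-2-methyl-3-(3,4,5-trimethoxyphenyl)oxirane (cis) | C[C@H]1O[C@H]1c1cc(OC)c(OC)c(OC)c1
A7 | alternative 3 | methyl (2R,3R)-5-methoxy-3-methyl-2-(3,4,5-trimethoxyphenyl)-2,3-dihydro-1,4-benzodioxine-7-carboxylate | COc1cc([C@H]2Oc3cc(C(=O)OC)cc(OC)c3O[C@@H]2C)cc(OC)c1OC
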